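**Strategy.** Everything rests on disconnecting C3–C4 of ring C of the upper flavan unit: the bond between the carbinol carbon C3 and the doubly benzylic C4 that carries ring A and C8 of the epigallocatechin unit. Since 3-OH and 4-H are cis and all three ring C substituents equatorial, this bond is the syn-hydrated form of a C3=C4 olefin. Ring-closing metathesis of a diene, a 1,1-diarylethylene tethered to an aryl 1-arylallyl ether, closes ring C through this bond. The diene comes from purchased (−)-epigallocatechin and an ether whose C2 is set by iridium catalysis; one hydroboration then relays C2 to C3 and C4.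

Key step: step 9

Assumption: the configuration of the ether made in step 7 is taken to be controlled by the phosphoramidite ligand alone; the ligand enantiomer written is the one expected to give the (S)-ether, and its antipode would be used if the sense of induction proves opposite.

**Step 1**
Reactants: 1 (−)-epigallocatechin
Product: 2 5,7,3',4',5'-penta-O-benzyl-(−)-epigallocatechin
Conditions: BnBr (5.5 equiv), K2CO3, DMF, 0 °C → rt, argon
Reagents that add atoms: benzyl bromide BrCc1ccccc1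
Why: Williamson etherification in which K2CO3 deprotonates only the five phenols, so the secondary 3-OH stays free, and the low temperature should limit C-benzylation and epimerisation at C2, whose configuration, like that at C3, is bought with 1.

**Step 2**
Reactants: 2 5,7,3',4',5'-penta-O-benzyl-(−)-epigallocatechin
Product: 3 3,5,7,3',4',5'-hexa-O-benzyl-(−)-epigallocatechin
Conditions: NaH, BnBr, n-Bu4NI (cat.), THF/DMF, 0 °C → rt
Reagents that add atoms: benzyl bromide BrCc1ccccc1
Why: Williamson etherification of the secondary alkoxide, which removes the only acidic proton before the organolithium step and adds a group that leaves with the others in step 11.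

**Step 3**
Reactants: 3 3,5,7,3',4',5'-hexa-O-benzyl-(−)-epigallocatechin
Product: 4 8-bromo-3,5,7,3',4',5'-hexa-O-benzyl-(−)-epigallocatechin
Conditions: NBS (1.05 equiv), CH2Cl2, −78 °C → rt, dark
Reagents that add atoms: N-bromosuccinimide O=C1CCC(=O)N1Br
Why: Electrophilic aromatic bromination of the phloroglucinol-type ring, which in per-O-alkylated flavan-3-ols should occur at C8 in preference to C6 and to the less activated pyrogallol ring.

**Step 4**
Reactants: 5 3,4,5-tris(benzyloxy)benzaldehyde; 6 triethyl phosphonoacetate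
Product: 7 ethyl (E)-3-[3,4,5-tris(benzyloxy)phenyl]prop-2-enoate
Conditions: NaH, THF, 0 °C → rt
Reagents that add atoms: none
Why: Horner–Wadsworth–Emmons olefination of an aromatic aldehyde with a stabilised phosphonate anion, which should give the E-cinnamate.

**Step 5**
Reactants: 7 ethyl (E)-3-[3,4,5-tris(benzyloxy)phenyl]prop-2-enoate
Product: 8 (E)-3-[3,4,5-tris(benzyloxy)phenyl]prop-2-en-1-ol
Conditions: i-Bu2AlH (2.5 equiv), CH2Cl2, −78 → 0 °C; Rochelle salt work-up
Reagents that add atoms: none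
Why: 1,2-Reduction of the unsaturated ester by the aluminium hydride to the allylic alcohol, leaving olefin geometry and benzyl ethers untouched.

**Step 6**
Reactants: 8 (E)-3-[3,4,5-tris(benzyloxy)phenyl]prop-2-en-1-ol
Product: 9 methyl (E)-3-[3,4,5-tris(benzyloxy)phenyl]prop-2-en-1-yl carbonate
Conditions: ClCO2Me, pyridine, DMAP (cat.), CH2Cl2, 0 °C
Reagents that add atoms: methyl chloroformate COC(=O)Cl
Why: O-Acylation of the primary allylic alcohol, which installs the carbonate leaving group needed for the π-allyl step.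

**Step 7**
Reactants: 9 methyl (E)-3-[3,4,5-tris(benzyloxy)phenyl]prop-2-en-1-yl carbonate; 10 1-[4-(benzyloxy)-2-hydroxyphenyl]ethan-1-one
Product: 11 1-[4-(benzyloxy)-2-{[(1S)-1-[3,4,5-tris(benzyloxy)phenyl]prop-2-en-1-yl]oxy}phenyl]ethan-1-one
Conditions: 10 (2 equiv), NaH (2 equiv), THF; then 9, [Ir(cod)Cl]2 (2 mol %), (Sa,Sc,Sc)-O,O'-(1,1'-binaphthalene-2,2'-diyl) N,N-bis(1-phenylethyl)phosphoramidite (4 mol %, catalyst pre-activated with n-PrNH2), THF, 50 °C; stopped at full conversion
Reagents that add atoms: none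
Why: Iridium-catalysed asymmetric allylic etherification (Tsuji–Trost-type substitution through a cyclometalated phosphoramidite iridium π-allyl complex), in which the aryloxide should attack the aryl-bearing allyl terminus to give the branched ether and the ligand controls the face, setting the future C2 as S (the spatial arrangement that is R in the target).

**Step 8**
Reactants: 4 8-bromo-3,5,7,3',4',5'-hexa-O-benzyl-(−)-epigallocatechin; 11 1-[4-(benzyloxy)-2-{[(1S)-1-[3,4,5-tris(benzyloxy)phenyl]prop-2-en-1-yl]oxy}phenyl]ethan-1-one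
Product: 14 1,1-diarylethylene diene, via aryllithium 12 (not isolated), via tertiary carbinol 13 (not isolated)
Conditions: 4 (1.3 equiv), n-BuLi (1.25 equiv), THF, −78 °C; then 11, −78 → −20 °C; then PPTS (1.6 equiv), 0 → 45 °C
Reagents that add atoms: none
Why: Bromine–lithium exchange, 1,2-addition of the aryllithium to the aryl methyl ketone and E1 dehydration of the 1,1-diarylethanol, whose cation is stabilised by both polyalkoxyaryl rings so that a mild pyridinium acid suffices and the allylic ether with its stereocentre should survive; no stereocentre is created.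

**Step 9**
Reactants: 14 1,1-diarylethylene diene
Product: 15 (2S)-7-(benzyloxy)-2-[3,4,5-tris(benzyloxy)phenyl]-4-[(2R,3R)-3,5,7-tris(benzyloxy)-2-[3,4,5-tris(benzyloxy)phenyl]chroman-8-yl]-2H-chromene
Conditions: second-generation Hoveyda–Grubbs catalyst RuCl2(H2IMes)(=CH-C6H4-2-O-i-Pr) (10 mol %), 1,4-benzoquinone (10 mol %), toluene (0.005 M), 80 °C, argon sparge
Reagents that add atoms: none
Why: The ruthenium alkylidene should initiate at the monosubstituted allylic olefin, add across the 1,1-diarylethylene in an intramolecular [2+2] step and cyclorevert, which forms C3=C4 and releases ethene (olefin metathesis by the metallacyclobutane mechanism). The closest known reaction type is the ring-closing metathesis of 2-(1-substituted vinyl)phenyl allyl ethers to 4-substituted 2H-chromenes. The six-membered pyran ring C (O1–C2–C3–C4–C4a–C8a) is closed by metathesis with the new double bond endocyclic and therefore cis. No stereocentre is created: C2 is neither ionised nor deprotonated under neutral ruthenium conditions, and the step delivers the prochiral C3=C4 on which step 10 sets C3 and C4 in one syn addition. The step needs ring closure to win over intermolecular metathesis and over olefin migration to the enol ether; high dilution, the inability of the 1,1-diarylethylene to homodimerise, removal of ethene and benzoquinone as hydride scavenger should secure this.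

**Step 10**
Reactants: 15 the 2H-chromene from step 9
Product: 17 (2R,3S,4S)-7-(benzyloxy)-2-[3,4,5-tris(benzyloxy)phenyl]-4-[(2R,3R)-3,5,7-tris(benzyloxy)-2-[3,4,5-tris(benzyloxy)phenyl]chroman-8-yl]chroman-3-ol, via alkylborane 16 (not isolated)
Conditions: BH3·THF (4 equiv), THF, 0 °C → rt; then NaOH (3 M aq), H2O2 (30 %), 0 °C → rt
Reagents that add atoms: hydrogen peroxide OO
Why: Hydroboration–oxidation in which BH3 should add syn across C3=C4 with boron on the less substituted C3 and from the face anti to the C2 aryl group, and oxidation with retention then gives 3-OH trans to both aryl groups, so that C3 (S) and C4 (S) are set together by substrate control from C2 (whose descriptor changes from S to R only through the priority rules).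

**Step 11**
Reactants: 17 the deca-O-benzyl flavan-3-ol dimer from step 10
Product: 18 CNP0275321.3, robinetinidol-(4α→8)-epigallocatechin
Conditions: H2 (1 atm), Pd(OH)2/C, THF/MeOH (1:1), rt; filtration under argon, lyophilisation
Reagents that add atoms: none
Why: Hydrogenolysis of the ten benzyl ethers under neutral conditions, which should leave the two C2–O1 benzylic ring bonds, the C4–C8 interflavan bond and all five stereocentres untouched.

**Compound list**

1 | (−)-epigallocatechin, (2R,3R)-2-(3,4,5-trihydroxyphenyl)chromane-3,5,7-triol | Oc1cc(O)c2c(c1)O[C@H](c1cc(O)c(O)c(O)c1)[C@H](O)C2 | starting material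

2 | 5,7,3',4',5'-penta-O-benzyl-(−)-epigallocatechin, (2R,3R)-5,7-bis(benzyloxy)-2-[3,4,5-tris(benzyloxy)phenyl]chroman-3-ol | c1ccccc1COc1cc(OCc3ccccc3)c2c(c1)O[C@H](c1cc(OCc3ccccc3)c(OCc3ccccc3)c(OCc3ccccc3)c1)[C@H](O)C2 | intermediate

3 | 3,5,7,3',4',5'-hexa-O-benzyl-(−)-epigallocatechin, (2R,3R)-3,5,7-tris(benzyloxy)-2-[3,4,5-tris(benzyloxy)phenyl]chromane | c1ccccc1COc1cc(OCc3ccccc3)c2c(c1)O[C@H](c1cc(OCc3ccccc3)c(OCc3ccccc3)c(OCc3ccccc3)c1)[C@H](OCc1ccccc1)C2 | intermediate

4 | (2R,3R)-8-bromo-3,5,7-tris(benzyloxy)-2-[3,4,5-tris(benzyloxy)phenyl]chromane | Brc1c(OCc3ccccc3)cc(OCc3ccccc3)c2c1O[C@H](c1cc(OCc3ccccc3)c(OCc3ccccc3)c(OCc3ccccc3)c1)[C@H](OCc1ccccc1)C2 | intermediate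

5 | 3,4,5-tris(benzyloxy)benzaldehyde | O=Cc1cc(OCc2ccccc2)c(OCc2ccccc2)c(OCc2ccccc2)c1 | starting material

6 | triethyl phosphonoacetate | CCOC(=O)CP(=O)(OCC)OCC | starting material

7 | ethyl (E)-3-[3,4,5-tris(benzyloxy)phenyl]prop-2-enoate | CCOC(=O)/C=C/c1cc(OCc2ccccc2)c(OCc2ccccc2)c(OCc2ccccc2)c1 | intermediate

8 | (E)-3-[3,4,5-tris(benzyloxy)phenyl]prop-2-en-1-ol | OC/C=C/c1cc(OCc2ccccc2)c(OCc2ccccc2)c(OCc2ccccc2)c1 | intermediate

9 | methyl (E)-3-[3,4,5-tris(benzyloxy)phenyl]prop-2-en-1-yl carbonate | COC(=O)OC/C=C/c1cc(OCc2ccccc2)c(OCc2ccccc2)c(OCc2ccccc2)c1 | intermediate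

10 | 1-[4-(benzyloxy)-2-hydroxyphenyl]ethan-1-one | CC(=O)c1ccc(OCc2ccccc2)cc1O | starting material

11 | 1-[4-(benzyloxy)-2-{[(1S)-1-[3,4,5-tris(benzyloxy)phenyl]prop-2-en-1-yl]oxy}phenyl]ethan-1-one | CC(=O)c1ccc(OCc2ccccc2)cc1O[C@H](c1cc(OCc2ccccc2)c(OCc2ccccc2)c(OCc2ccccc2)c1)C=C | intermediate

12 | 8-lithio derivative of 3 (aryllithium, not isolated) | [Li]c1c(OCc3ccccc3)cc(OCc3ccccc3)c2c1O[C@H](c1cc(OCc3ccccc3)c(OCc3ccccc3)c(OCc3ccccc3)c1)[C@H](OCc1ccccc1)C2 | intermediate

13 | 1-(ring A aryl of 11)-1-(chroman-8-yl of 3)ethan-1-ol, lithium alkoxide in the flask, both epimers at the carbinol carbon (not isolated) | CC(O)(c1ccc(OCc2ccccc2)cc1O[C@H](c1cc(OCc2ccccc2)c(OCc2ccccc2)c(OCc2ccccc2)c1)C=C)c1c(OCc3ccccc3)cc(OCc3ccccc3)c2c1O[C@H](c1cc(OCc3ccccc3)c(OCc3ccccc3)c(OCc3ccccc3)c1)[C@H](OCc1ccccc1)C2 | intermediate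

14 | (2R,3R)-8-{1-[4-(benzyloxy)-2-{[(1S)-1-[3,4,5-tris(benzyloxy)phenyl]prop-2-en-1-yl]oxy}phenyl]ethenyl}-3,5,7-tris(benzyloxy)-2-[3,4,5-tris(benzyloxy)phenyl]chromane | C=C(c1ccc(OCc2ccccc2)cc1O[C@H](c1cc(OCc2ccccc2)c(OCc2ccccc2)c(OCc2ccccc2)c1)C=C)c1c(OCc3ccccc3)cc(OCc3ccccc3)c2c1O[C@H](c1cc(OCc3ccccc3)c(OCc3ccccc3)c(OCc3ccccc3)c1)[C@H](OCc1ccccc1)C2 | intermediate

15 | (2S)-7-(benzyloxy)-2-[3,4,5-tris(benzyloxy)phenyl]-4-[(2R,3R)-3,5,7-tris(benzyloxy)-2-[3,4,5-tris(benzyloxy)phenyl]chroman-8-yl]-2H-chromene | c1ccccc1COc1ccc2c(c1)O[C@H](c1cc(OCc3ccccc3)c(OCc3ccccc3)c(OCc3ccccc3)c1)C=C2c1c(OCc3ccccc3)cc(OCc3ccccc3)c2c1O[C@H](c1cc(OCc3ccccc3)c(OCc3ccccc3)c(OCc3ccccc3)c1)[C@H](OCc1ccccc1)C2 | intermediate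

16 | 3-boranyl derivative of 15 (C3–BH2, 4-H cis to boron, configuration as in 17; not isolated) | c1ccccc1COc1ccc2c(c1)O[C@H](c1cc(OCc3ccccc3)c(OCc3ccccc3)c(OCc3ccccc3)c1)[C@@H](B)[C@@H]2c1c(OCc3ccccc3)cc(OCc3ccccc3)c2c1O[C@H](c1cc(OCc3ccccc3)c(OCc3ccccc3)c(OCc3ccccc3)c1)[C@H](OCc1ccccc1)C2 | intermediate

17 | (2R,3S,4S)-7-(benzyloxy)-2-[3,4,5-tris(benzyloxy)phenyl]-4-[(2R,3R)-3,5,7-tris(benzyloxy)-2-[3,4,5-tris(benzyloxy)phenyl]chroman-8-yl]chroman-3-ol | c1ccccc1COc1ccc2c(c1)O[C@H](c1cc(OCc3ccccc3)c(OCc3ccccc3)c(OCc3ccccc3)c1)[C@@H](O)[C@@H]2c1c(OCc3ccccc3)cc(OCc3ccccc3)c2c1O[C@H](c1cc(OCc3ccccc3)c(OCc3ccccc3)c(OCc3ccccc3)c1)[C@H](OCc1ccccc1)C2 | intermediate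

18 | CNP0275321.3, (2R,3S,4S)-2-(3,4,5-trihydroxyphenyl)-4-[(2R,3R)-3,5,7-trihydroxy-2-(3,4,5-trihydroxyphenyl)chroman-8-yl]chromane-3,7-diol | Oc1ccc2c(c1)O[C@H](c1cc(O)c(O)c(O)c1)[C@@H](O)[C@@H]2c1c(O)cc(O)c2c1O[C@H](c1cc(O)c(O)c(O)c1)[C@H](O)C2 | target

**Count**

Total steps: 11. Longest linear sequence: 8 steps (steps 4 to 11, from aldehyde 5).

**Steps most likely to fail**

Step 9 (key step). The ruthenium alkylidene formed at the allyl terminus may fail to add across the tri-ortho-substituted 1,1-diarylethylene, so that intermolecular metathesis or migration of the allyl double bond to the enol ether takes over. The fallback is a carbonyl–olefin ring closure with a stoichiometric alkylidene, which still closes ring C through C3–C4. It sets out from 9 and 4. Commercial 4-(benzyloxy)-2-hydroxybenzaldehyde is etherified with 9 under the conditions of step 7 to give (S)-4-(benzyloxy)-2-{1-[3,4,5-tris(benzyloxy)phenyl]prop-2-en-1-yloxy}benzaldehyde F1. Aryllithium 12, made from 4 with n-BuLi as in step 8, is added at −78 °C to give the diarylmethanol F2. Dess–Martin periodinane with NaHCO3 in CH2Cl2 should give the diaryl ketone F3. One equivalent of Mo(=CHCMe2Ph)(=N-2,6-i-Pr2C6H3)[OCMe(CF3)2]2 in benzene at rt should exchange the alkylidene at the terminal olefin and then olefinate the ketone intramolecularly, which returns the route at 15.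

Step 7. The chelated ortho-acetyl phenoxide may be too weak a nucleophile, or the catalyst may re-ionise the branched ether, with loss of regio- and enantiopurity. The fallback sets the stereocentre on the alcohol and transfers it with inversion. It sets out from 5 and 10. Catalytic asymmetric vinylation of 5 with Zn(CH=CH2)2 and (+)-3-exo-(dimethylamino)isoborneol (5 mol %, the enantiomer expected to give the R carbinol) in toluene at 0 °C should give (R)-1-[3,4,5-tris(benzyloxy)phenyl]prop-2-en-1-ol F4. Mitsunobu etherification of F4 with 10 (PPh3, DIAD, toluene, −20 °C) should give 11 with inversion, where the route is rejoined.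

Step 8. The hindered aryllithium may enolise the methyl ketone instead of adding to it, or the allylic ether may ionise during the acid-induced dehydration. The fallback is a palladium–carbene cross-coupling carried out before the allylic ether is in place. It sets out from 10, 4 and 9. 10 is protected (2-(trimethylsilyl)ethoxymethyl chloride, i-Pr2NEt, CH2Cl2) as the SEM ether F5 and condensed with TsNHNH2 in MeOH to the N-tosylhydrazone F6. Coupling of F6 with 4 (Pd2(dba)3, XPhos, LiOtBu, dioxane, 100 °C) should give the SEM-protected 1,1-diarylethylene F7 by carbene migratory insertion and β-hydride elimination. n-Bu4NF in THF/DMPU at 60 °C should free the phenol F8. Iridium-catalysed etherification of F8 with 9 as in step 7 rejoins the route at 14.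

**Further compounds**

F1 | step 9 | (S)-4-(benzyloxy)-2-{1-[3,4,5-tris(benzyloxy)phenyl]prop-2-en-1-yloxy}benzaldehyde | O=Cc1ccc(OCc2ccccc2)cc1O[C@H](c1cc(OCc2ccccc2)c(OCc2ccccc2)c(OCc2ccccc2)c1)C=C

F2 | step 9 | diarylmethanol from 12 and F1 (both epimers at the carbinol carbon) | OC(c1ccc(OCc2ccccc2)cc1O[C@H](c1cc(OCc2ccccc2)c(OCc2ccccc2)c(OCc2ccccc2)c1)C=C)c1c(OCc3ccccc3)cc(OCc3ccccc3)c2c1O[C@H](c1cc(OCc3ccccc3)c(OCc3ccccc3)c(OCc3ccccc3)c1)[C@H](OCc1ccccc1)C2

F3 | step 9 | diaryl ketone, [4-(benzyloxy)-2-{(1S)-1-[3,4,5-tris(benzyloxy)phenyl]prop-2-en-1-yloxy}phenyl][(2R,3R)-3,5,7-tris(benzyloxy)-2-[3,4,5-tris(benzyloxy)phenyl]chroman-8-yl]methanone | O=C(c1ccc(OCc2ccccc2)cc1O[C@H](c1cc(OCc2ccccc2)c(OCc2ccccc2)c(OCc2ccccc2)c1)C=C)c1c(OCc3ccccc3)cc(OCc3ccccc3)c2c1O[C@H](c1cc(OCc3ccccc3)c(OCc3ccccc3)c(OCc3ccccc3)c1)[C@H](OCc1ccccc1)C2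

F4 | step 7 | (R)-1-[3,4,5-tris(benzyloxy)phenyl]prop-2-en-1-ol | O[C@@H](c1cc(OCc2ccccc2)c(OCc2ccccc2)c(OCc2ccccc2)c1)C=C

F5 | step 8 | 1-[4-(benzyloxy)-2-{[2-(trimethylsilyl)ethoxy]methoxy}phenyl]ethan-1-one | CC(=O)c1ccc(OCc2ccccc2)cc1OCOCC[Si](C)(C)C

F6 | step 8 | N-tosylhydrazone of F5 | CC(=NNS(=O)(=O)c1ccc(C)cc1)c1ccc(OCc2ccccc2)cc1OCOCC[Si](C)(C)C

F7 | step 8 | (2R,3R)-8-{1-[4-(benzyloxy)-2-{[2-(trimethylsilyl)ethoxy]methoxy}phenyl]ethenyl}-3,5,7-tris(benzyloxy)-2-[3,4,5-tris(benzyloxy)phenyl]chromane | C=C(c1ccc(OCc2ccccc2)cc1OCOCC[Si](C)(C)C)c1c(OCc3ccccc3)cc(OCc3ccccc3)c2c1O[C@H](c1cc(OCc3ccccc3)c(OCc3ccccc3)c(OCc3ccccc3)c1)[C@H](OCc1ccccc1)C2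

F8 | step 8 | 5-(benzyloxy)-2-{1-[(2R,3R)-3,5,7-tris(benzyloxy)-2-[3,4,5-tris(benzyloxy)phenyl]chroman-8-yl]ethenyl}phenol | C=C(c1ccc(OCc2ccccc2)cc1O)c1c(OCc3ccccc3)cc(OCc3ccccc3)c2c1O[C@H](c1cc(OCc3ccccc3)c(OCc3ccccc3)c(OCc3ccccc3)c1)[C@H](OCc1ccccc1)C2
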